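Ring B (C5–C10; halimane numbering, ring A = C1–C5 plus C10) is disconnected across C5–C6 and C9–C10. Both bonds form in one flask by a regiospecific Robinson-type annulation: the C5 enolate of an enantioenriched 3-methyl-3-(methoxycarbonyl)cyclohexanone (ring A, C4 already quaternary) adds to an α-silyl vinyl ketone that carries C6–C9 and side-chain carbons C11–C14, and aldol condensation closes ring B as a C8-oxo-Δ9(10)-octalin. The feature exploited is the C1=C10 alkene lying β,γ to C8 and next to quaternary C9: deconjugative C9-methylation of that enone later creates both, and the C8 carbonyl becomes the C17 methyl.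

Key step: step 4

Remark on numbering: C18 is the ester carbon and C19 the methyl on C4; C17 is the methyl on C8; C20 is the methyl on C9; C11–C16 is the side chain (C15 = CH2OH, C16 = methyl on C13).

Assumption: in step 3 the antipode of the chiral NHC ligand is chosen that delivers methyl to the face of C4 giving the S centre; the sense of induction is to be confirmed on the first run and the mirror-image ligand taken otherwise.

Step 1
Reactants: 1 hex-5-ynoic acid
Product: 3 N-methoxy-N-methylhex-5-ynamide, via acyl imidazole 2 (not isolated)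
Conditions: CDI, CH2Cl2, rt; then MeNHOMe·HCl, rt
Reagents that add atoms: N,O-dimethylhydroxylamine hydrochloride (CNOC.Cl)
Why: Acyl-imidazole activation followed by aminolysis (Weinreb amide formation) is routine for an unhindered acid, and the terminal alkyne is inert.

Step 2
Reactants: 3 N-methoxy-N-methylhex-5-ynamide; 4 (1-bromoethenyl)trimethylsilane
Product: 6 2-(trimethylsilyl)oct-1-en-7-yn-3-one, via silylvinyllithium 5 (not isolated)
Conditions: 4 (2.3 equiv), t-BuLi (4.6 equiv), Et2O, −78 °C; then 3, −78 → −20 °C; H2O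
Reagents that add atoms: none
Why: Bromine–lithium exchange and acyl substitution on the Weinreb amide, whose chelated tetrahedral adduct prevents over-addition, should give the α-silyl enone; one extra equivalent of 5 is consumed by the acidic alkyne C–H, which is restored on work-up.

Step 3
Reactants: 7 methyl 3-oxocyclohex-1-ene-1-carboxylate
Product: 9 methyl (S)-1-methyl-3-[(trimethylsilyl)oxy]cyclohex-2-ene-1-carboxylate, via methylzinc enolate 8 (not isolated)
Conditions: (CuOTf)2·C6H6 (2.5 mol %), chiral sulfonate-bearing imidazolinium salt (NHC precursor, 5 mol %), Me2Zn (3 equiv), t-BuOMe, −30 °C; then TMSOTf, −78 → 0 °C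
Reagents that add atoms: dimethylzinc (C[Zn]C); trimethylsilyl trifluoromethanesulfonate (C[Si](C)(C)OS(=O)(=O)C(F)(F)F)
Why: Copper-catalysed asymmetric conjugate addition of a dialkylzinc to a cyclic γ-keto ester puts methyl on C4 (β to the ketone), the chiral NHC complex formed from (CuOTf)2·C6H6 selecting the enantiotopic face and so setting the quaternary centre C4 (S), and O-silylation of zinc enolate 8 fixes the enol double bond at C5=C10.

Step 4
Reactants: 9 methyl (S)-1-methyl-3-[(trimethylsilyl)oxy]cyclohex-2-ene-1-carboxylate; 6 2-(trimethylsilyl)oct-1-en-7-yn-3-one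
Product: 13 methyl (1S,8aR)-5-(but-3-yn-1-yl)-1-methyl-6-oxo-1,2,3,4,6,7,8,8a-octahydronaphthalene-1-carboxylate, via potassium enolate 10 (not isolated), via silyl diketone 11 (not isolated), via diketone 12 (not isolated)
Conditions: KOtBu (1.0 equiv), THF, −30 °C; 6, −78 → −20 °C; then NaOMe, MeOH, rt → 60 °C
Reagents that add atoms: none
Why: Alkoxide cleavage of the silyl enol ether gives the potassium enolate regiospecifically at C5; Michael addition to the α-silyl enone forms C5–C6 and leaves a silyl-stabilised enolate that cannot equilibrate; methoxide then removes the silyl group and the C9 enolate of the side-chain ketone closes ring B on the C10 carbonyl, dehydration making C9=C10 (the C9–C10 bond). The closest known reaction type is the α-silyl vinyl ketone (Stork–Ganem) variant of the Robinson annulation, applied to a regiospecifically generated enolate flanked by a quaternary carbon. Ring B closes by a 6-(enolexo)-exo-trig aldol addition followed by E1cB dehydration. The new stereocentre C5 is controlled by C4: the acceptor approaches anti to the C4 methyl, on the face of the flatter ester, so that C6 is cis to C18 and H5 cis to C19. The step needs C5-versus-C1 regioselectivity, secured by the isolated enol ether 9 and the fast, non-equilibrating silyl enone, and fused-versus-bridged aldol selectivity, secured by irreversible dehydration of the fused ketol. The facial preference at C5 is expected to be moderate, and the C5 epimers of 13 are separable diastereomers.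

Step 5
Reactants: 13 methyl (1S,8aR)-5-(but-3-yn-1-yl)-1-methyl-6-oxo-1,2,3,4,6,7,8,8a-octahydronaphthalene-1-carboxylate
Product: 15 methyl (1S,5R,8aR)-5-(but-3-yn-1-yl)-1,5-dimethyl-6-oxo-1,2,3,5,6,7,8,8a-octahydronaphthalene-1-carboxylate, via potassium dienolate 14 (not isolated)
Conditions: KOtBu (1.2 equiv), t-BuOH/THF, 0 °C; MeI, 0 °C → rt
Reagents that add atoms: iodomethane (CI)
Why: Deconjugative α-alkylation of the enone through its thermodynamic heteroannular dienolate (γ-deprotonation at C1) should methylate C9, creating the quaternary centre and leaving the alkene at C1=C10; iodomethane enters axially through a chair-like transition state on the face of the pseudoaxial H5, so C20 ends cis to H5.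

Step 6
Reactants: 15 methyl (1S,5R,8aR)-5-(but-3-yn-1-yl)-1,5-dimethyl-6-oxo-1,2,3,5,6,7,8,8a-octahydronaphthalene-1-carboxylate
Product: 16 methyl (1S,5S,8aR)-5-(but-3-yn-1-yl)-1,5-dimethyl-6-methylidene-1,2,3,5,6,7,8,8a-octahydronaphthalene-1-carboxylate
Conditions: Ph3PCH3Br (3 equiv), KOtBu (2.8 equiv), toluene, 90 °C
Reagents that add atoms: methyltriphenylphosphonium bromide (C[P+](c1ccccc1)(c1ccccc1)c1ccccc1.[Br-])
Why: Wittig methylenation under forcing conditions is established for α-quaternary cyclohexanones; C9 cannot epimerise and the hindered tertiary ester and the alkyne do not react with the ylide.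

Step 7
Reactants: 16 methyl (1S,5S,8aR)-5-(but-3-yn-1-yl)-1,5-dimethyl-6-methylidene-1,2,3,5,6,7,8,8a-octahydronaphthalene-1-carboxylate
Product: 19 methyl (1S,5S,8aR)-5-[(3E)-5-hydroxy-3-methylpent-3-en-1-yl]-1,5-dimethyl-6-methylidene-1,2,3,5,6,7,8,8a-octahydronaphthalene-1-carboxylate, via alkenylalane 17 (not isolated), via lithium alanate 18 (not isolated)
Conditions: AlMe3 (3 equiv), Cp2ZrCl2 (0.25 equiv), CH2Cl2, 0 °C → rt; then MeLi, THF, −78 °C; (CH2O)n, −78 °C → rt
Reagents that add atoms: trimethylaluminium (C[Al](C)C); formaldehyde as paraformaldehyde (C=O)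
Why: Negishi zirconium-catalysed methylalumination of the terminal alkyne is syn with aluminium on the terminal carbon, and the derived alanate adds to formaldehyde with retention, so the E-trisubstituted allylic alcohol (C13=C14, C16, C15) is formed while the 1,1-disubstituted and trisubstituted alkenes and the shielded α-quaternary ester stay untouched.

Step 8
Reactants: 19 methyl (1S,5S,8aR)-5-[(3E)-5-hydroxy-3-methylpent-3-en-1-yl]-1,5-dimethyl-6-methylidene-1,2,3,5,6,7,8,8a-octahydronaphthalene-1-carboxylate
Product: 20 methyl (1S,5S,6R,8aR)-5-[(3E)-5-hydroxy-3-methylpent-3-en-1-yl]-1,5,6-trimethyl-1,2,3,5,6,7,8,8a-octahydronaphthalene-1-carboxylate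
Conditions: RhCl(PPh3)3 (10 mol %), H2 (1 atm), benzene/EtOH, rt
Reagents that add atoms: none
Why: Homogeneous hydrogenation with RhCl(PPh3)3 reduces the 1,1-disubstituted exocyclic alkene much faster than the two trisubstituted alkenes, and hydrogen is delivered to C8 from the face opposite the axial C20 methyl on C9, so C17 becomes equatorial and cis to C20 (8R), which is also the more stable arrangement.

Step 9
Reactants: 20 methyl (1S,5S,6R,8aR)-5-[(3E)-5-hydroxy-3-methylpent-3-en-1-yl]-1,5,6-trimethyl-1,2,3,5,6,7,8,8a-octahydronaphthalene-1-carboxylate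
Product: 21 methyl (1S,5S,6R,8aR)-5-{2-[(2S,3S)-3-(hydroxymethyl)-2-methyloxiran-2-yl]ethyl}-1,5,6-trimethyl-1,2,3,5,6,7,8,8a-octahydronaphthalene-1-carboxylate
Conditions: Ti(OiPr)4 (10 mol %), L-(+)-diethyl tartrate (12 mol %), TBHP, 4 Å MS, CH2Cl2, −20 °C
Reagents that add atoms: tert-butyl hydroperoxide (CC(C)(C)OO)
Why: Katsuki–Sharpless asymmetric epoxidation touches only the allylic-alcohol alkene, and with L-(+)-diethyl tartrate an E-3-methylalk-2-en-1-ol of this type is epoxidised under reagent control to the 13S,14S (oxirane 2S,3S) epoxy alcohol.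

Compound list
1 | hex-5-ynoic acid | OC(=O)CCCC#C | starting material
2 | 1-(hex-5-ynoyl)-1H-imidazole | O=C(CCCC#C)n1ccnc1 | intermediate
3 | N-methoxy-N-methylhex-5-ynamide | CON(C)C(=O)CCCC#C | intermediate
4 | (1-bromoethenyl)trimethylsilane | C=C(Br)[Si](C)(C)C | starting material
5 | [1-(trimethylsilyl)ethenyl]lithium | [Li]C(=C)[Si](C)(C)C | intermediate
6 | 2-(trimethylsilyl)oct-1-en-7-yn-3-one | C=C([Si](C)(C)C)C(=O)CCCC#C | intermediate
7 | methyl 3-oxocyclohex-1-ene-1-carboxylate | COC(=O)C1=CC(=O)CCC1 | starting material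
8 | methylzinc (S)-3-(methoxycarbonyl)-3-methylcyclohex-1-en-1-olate | COC(=O)[C@@]1(C)CCCC(O[Zn]C)=C1 | intermediate
9 | methyl (S)-1-methyl-3-[(trimethylsilyl)oxy]cyclohex-2-ene-1-carboxylate | COC(=O)[C@@]1(C)CCCC(O[Si](C)(C)C)=C1 | intermediate
10 | potassium (S)-3-(methoxycarbonyl)-3-methylcyclohex-1-en-1-olate | COC(=O)[C@@]1(C)CCCC([O-])=C1.[K+] | intermediate
11 | methyl (1S,2S)-1-methyl-3-oxo-2-[3-oxo-2-(trimethylsilyl)oct-7-yn-1-yl]cyclohexane-1-carboxylate (both epimers at the silyl-bearing carbon; present as its potassium enolate) | COC(=O)[C@@]1(C)CCCC(=O)[C@H]1CC([Si](C)(C)C)C(=O)CCCC#C | intermediate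
12 | methyl (1S,2S)-1-methyl-3-oxo-2-(3-oxooct-7-yn-1-yl)cyclohexane-1-carboxylate | COC(=O)[C@@]1(C)CCCC(=O)[C@H]1CCC(=O)CCCC#C | intermediate
13 | methyl (1S,8aR)-5-(but-3-yn-1-yl)-1-methyl-6-oxo-1,2,3,4,6,7,8,8a-octahydronaphthalene-1-carboxylate | COC(=O)[C@@]1(C)CCCC2=C(CCC#C)C(=O)CC[C@@H]12 | intermediate
14 | potassium heteroannular dienolate of 13 (enolate oxygen on C8, double bonds C8=C9 and C10=C1, C4 and C5 as in 13) | COC(=O)[C@@]1(C)CCC=C2[C@H]1CCC([O-])=C2CCC#C.[K+] | intermediate
15 | methyl (1S,5R,8aR)-5-(but-3-yn-1-yl)-1,5-dimethyl-6-oxo-1,2,3,5,6,7,8,8a-octahydronaphthalene-1-carboxylate | COC(=O)[C@@]1(C)CCC=C2[C@H]1CCC(=O)[C@]2(C)CCC#C | intermediate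
16 | methyl (1S,5S,8aR)-5-(but-3-yn-1-yl)-1,5-dimethyl-6-methylidene-1,2,3,5,6,7,8,8a-octahydronaphthalene-1-carboxylate | COC(=O)[C@@]1(C)CCC=C2[C@H]1CCC(=C)[C@]2(C)CCC#C | intermediate
17 | alkenyl(dimethyl)alane from 16 (side chain CH2CH2C(CH3)=CH–AlMe2, E, aluminium trans to C12; ring system as in 16) | COC(=O)[C@@]1(C)CCC=C2[C@H]1CCC(=C)[C@]2(C)CC/C(C)=C/[Al](C)C | intermediate
18 | lithium trimethyl(alkenyl)alanate of 17 | COC(=O)[C@@]1(C)CCC=C2[C@H]1CCC(=C)[C@]2(C)CC/C(C)=C/[Al-](C)(C)C.[Li+] | intermediate
19 | methyl (1S,5S,8aR)-5-[(3E)-5-hydroxy-3-methylpent-3-en-1-yl]-1,5-dimethyl-6-methylidene-1,2,3,5,6,7,8,8a-octahydronaphthalene-1-carboxylate | COC(=O)[C@@]1(C)CCC=C2[C@H]1CCC(=C)[C@]2(C)CC/C(C)=C/CO | intermediate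
20 | methyl (1S,5S,6R,8aR)-5-[(3E)-5-hydroxy-3-methylpent-3-en-1-yl]-1,5,6-trimethyl-1,2,3,5,6,7,8,8a-octahydronaphthalene-1-carboxylate | COC(=O)[C@@]1(C)CCC=C2[C@H]1CC[C@@H](C)[C@]2(C)CC/C(C)=C/CO | intermediate
21 | methyl (1S,5S,6R,8aR)-5-{2-[(2S,3S)-3-(hydroxymethyl)-2-methyloxiran-2-yl]ethyl}-1,5,6-trimethyl-1,2,3,5,6,7,8,8a-octahydronaphthalene-1-carboxylate | COC(=O)[C@@]1(C)CCC=C2[C@H]1CC[C@@H](C)[C@]2(C)CC[C@]1(C)O[C@H]1CO | target

Total step count: 9. Longest linear sequence: 8 steps (steps 1, 2, 4, 5, 6, 7, 8, 9, from hex-5-ynoic acid); the ring A branch (step 3) joins at step 4.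

Steps most likely to fail

Step 4 (key step). What may go wrong: the C4 methyl and the C4 ester differ little in size, so facial discrimination while the C5–C6 bond forms may be poor, and C5 can epimerise at the 1,5-diketone stage; Michael addition at the neopentyl enolate carbon may also be slow. The fallback sets out from 7 and returns at 16; it builds C5 before C4 becomes quaternary. Enone ester 7 is reduced in the 1,4-sense with Cu(OAc)2·H2O, the DTBM-SEGPHOS antipode that gives the R product, and PhMe2SiH, giving the silyl enol ether methyl (R)-3-{[dimethyl(phenyl)silyl]oxy}cyclohex-2-ene-1-carboxylate F1. F1 is cleaved with KOtBu and annulated with 6 as in step 4 (NaOMe/MeOH kept at room temperature so that the ester α-centre is not touched); C6 now enters anti to the single C4 substituent, which is also the thermodynamic trans arrangement, giving methyl (1R,8aS)-5-(but-3-yn-1-yl)-6-oxo-1,2,3,4,6,7,8,8a-octahydronaphthalene-1-carboxylate F2. Deconjugative methylation (KOtBu, MeI) gives methyl (1R,5R,8aS)-5-(but-3-yn-1-yl)-5-methyl-6-oxo-1,2,3,5,6,7,8,8a-octahydronaphthalene-1-carboxylate F3, and Wittig methylenation gives methyl (1R,5S,8aS)-5-(but-3-yn-1-yl)-5-methyl-6-methylidene-1,2,3,5,6,7,8,8a-octahydronaphthalene-1-carboxylate F4. The ester enolate of F4 (LDA, 2.2 equiv, THF, −78 °C; the first equivalent is taken by the alkyne C–H) is then methylated with MeI anti to C6, which places C19 cis to H5 and gives 16.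

Step 7. What may go wrong: loss of chemoselectivity, that is attack of the methylaluminium or methyllithium species on the C18 ester, or sluggish hydroxymethylation of the alanate. The fallback sets out from 16 and returns at 19; it builds the allylic alcohol by carbonyl olefination instead of carbometalation. The alkyne of 16 is hydrated (Ph3PAuNTf2 cat., H2O, 1,4-dioxane, 60 °C) to the methyl ketone methyl (1S,5S,8aR)-1,5-dimethyl-6-methylidene-5-(3-oxobutyl)-1,2,3,5,6,7,8,8a-octahydronaphthalene-1-carboxylate F5. Horner–Wadsworth–Emmons olefination (triethyl phosphonoacetate, NaH, THF) gives the E-enoate methyl (1S,5S,8aR)-5-[(3E)-5-ethoxy-3-methyl-5-oxopent-3-en-1-yl]-1,5-dimethyl-6-methylidene-1,2,3,5,6,7,8,8a-octahydronaphthalene-1-carboxylate F6, the Z isomer being removed by chromatography. DIBAL-H (CH2Cl2, −78 °C) reduces the unhindered conjugated ethyl ester in preference to the α-quaternary methyl ester and gives 19.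

Step 8. What may go wrong: over-reduction of the allylic-alcohol alkene, alkene migration by rhodium hydride, or too slow a reaction at the alkene next to quaternary C9. The fallback sets out from 19 and returns at 21; it changes the order so that no competing allylic alkene is present and uses a metal-free reductant. Dienol 19 is first epoxidised (Ti(OiPr)4, L-(+)-diethyl tartrate, TBHP, as in step 9) to methyl (1S,5S,8aR)-5-{2-[(2S,3S)-3-(hydroxymethyl)-2-methyloxiran-2-yl]ethyl}-1,5-dimethyl-6-methylidene-1,2,3,5,6,7,8,8a-octahydronaphthalene-1-carboxylate F7. The exocyclic alkene of F7 is then reduced with diimide (2-nitrobenzenesulfonyl hydrazide, Et3N, CH2Cl2, rt), again from the face opposite the axial C20 methyl, which gives 21.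

Further compounds
F1 | step 4 | methyl (R)-3-{[dimethyl(phenyl)silyl]oxy}cyclohex-2-ene-1-carboxylate | COC(=O)[C@@H]1CCCC(O[Si](C)(C)c2ccccc2)=C1
F2 | step 4 | methyl (1R,8aS)-5-(but-3-yn-1-yl)-6-oxo-1,2,3,4,6,7,8,8a-octahydronaphthalene-1-carboxylate | COC(=O)[C@@H]1CCCC2=C(CCC#C)C(=O)CC[C@@H]12
F3 | step 4 | methyl (1R,5R,8aS)-5-(but-3-yn-1-yl)-5-methyl-6-oxo-1,2,3,5,6,7,8,8a-octahydronaphthalene-1-carboxylate | COC(=O)[C@@H]1CCC=C2[C@H]1CCC(=O)[C@]2(C)CCC#C
F4 | step 4 | methyl (1R,5S,8aS)-5-(but-3-yn-1-yl)-5-methyl-6-methylidene-1,2,3,5,6,7,8,8a-octahydronaphthalene-1-carboxylate | COC(=O)[C@@H]1CCC=C2[C@H]1CCC(=C)[C@]2(C)CCC#C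
F5 | step 7 | methyl (1S,5S,8aR)-1,5-dimethyl-6-methylidene-5-(3-oxobutyl)-1,2,3,5,6,7,8,8a-octahydronaphthalene-1-carboxylate | COC(=O)[C@@]1(C)CCC=C2[C@H]1CCC(=C)[C@]2(C)CCC(C)=O
F6 | step 7 | methyl (1S,5S,8aR)-5-[(3E)-5-ethoxy-3-methyl-5-oxopent-3-en-1-yl]-1,5-dimethyl-6-methylidene-1,2,3,5,6,7,8,8a-octahydronaphthalene-1-carboxylate | COC(=O)[C@@]1(C)CCC=C2[C@H]1CCC(=C)[C@]2(C)CC/C(C)=C/C(=O)OCC
F7 | step 8 | methyl (1S,5S,8aR)-5-{2-[(2S,3S)-3-(hydroxymethyl)-2-methyloxiran-2-yl]ethyl}-1,5-dimethyl-6-methylidene-1,2,3,5,6,7,8,8a-octahydronaphthalene-1-carboxylate | COC(=O)[C@@]1(C)CCC=C2[C@H]1CCC(=C)[C@]2(C)CC[C@]1(C)O[C@H]1CO
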